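**Plan**
- Retrosynthesis: the 3'-O-benzyl ether is removed last. The pyranone ring is then cut at O1–C8a, C4–C4a and O1–C2 in one operation, giving an aryne and an arylpropiolic acid.
- Enabling feature: ring A carries methoxy groups on C5, C6, C7 and C8 and is fused only through C4a and C8a. It therefore maps onto 3,4,5,6-tetramethoxybenzyne, whose two reacting carbons are equivalent.
- Forward, ring A arm: 1,2,3,4-tetramethoxybenzene is formylated, oxidised to the phenol, brominated and converted into the ortho-silylaryl triflate.
- Forward, ring B arm: 3-hydroxy-4,5-dimethoxybenzaldehyde is benzylated and homologated to the propiolic acid.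
- Ring C is the only ring formed and arises in the convergent aryne step; hydrogenolysis then frees the 3'-hydroxyl.
- Stereochemistry: the target has no stereocentre and no stereogenic double bond, so nothing has to be set.

Key step: step 8

Remark: the target is achiral, so the given SMILES describes its only stereoisomer; 1,2,3,4-tetramethoxybenzene and 3-hydroxy-4,5-dimethoxybenzaldehyde are taken as purchasable.

**Route**

Step 1
Reactants: 1 1,2,3,4-tetramethoxybenzene
Product: 3 2,3,4,5-tetramethoxybenzaldehyde, via chloro ether 2 (not isolated)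
Conditions: Cl2CHOMe, TiCl4, CH2Cl2, 0 °C; then ice-water
Reagents that add atoms: dichloromethyl methyl ether, COC(Cl)Cl; water, O
Why: Rieche formylation is a Friedel–Crafts-type substitution, and because C5 and C6 of the electron-rich ring are equivalent only one aldehyde should form once chloro ether 2 is hydrolysed.

Step 2
Reactants: 3 2,3,4,5-tetramethoxybenzaldehyde
Product: 5 2,3,4,5-tetramethoxyphenol, via aryl formate 4 (not isolated)
Conditions: mCPBA, CH2Cl2, 0 °C to rt; bicarbonate/thiosulfate wash; then K2CO3 (cat.), MeOH, rt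
Reagents that add atoms: mCPBA, O=C(OO)c1cccc(Cl)c1
Why: In this Baeyer–Villiger (Dakin-type) oxidation the electron-rich aryl group should migrate in preference to hydride, and the labile formate 4 is methanolysed only after the peracid has been removed, so the oxidisable phenol never meets the oxidant.

Step 3
Reactants: 5 2,3,4,5-tetramethoxyphenol
Product: 6 2-bromo-3,4,5,6-tetramethoxyphenol
Conditions: NBS (1.0 equiv), CH2Cl2, −78 to 0 °C, dark
Reagents that add atoms: N-bromosuccinimide, O=C1CCC(=O)N1Br
Why: Electrophilic aromatic bromination can only take the single unsubstituted position, which lies ortho to the hydroxyl, and one equivalent of NBS at low temperature should limit oxidation of the ring.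

Step 4
Reactants: 6 2-bromo-3,4,5,6-tetramethoxyphenol
Product: 9 2,3,4,5-tetramethoxy-6-(trimethylsilyl)phenyl trifluoromethanesulfonate, via silyl ether 7 (not isolated), via lithium silylphenoxide 8 (not isolated)
Conditions: HMDS, THF, 70 °C, then evaporate; n-BuLi, THF, −100 °C; Tf2O, −100 °C to rt
Reagents that add atoms: hexamethyldisilazane, C[Si](C)(C)N[Si](C)(C)C; triflic anhydride, O=S(=O)(OS(=O)(=O)C(F)(F)F)C(F)(F)F
Why: O-silylation, bromine–lithium exchange and an anionic 1,3 O-to-C silyl shift (retro-Brook rearrangement) should place silicon on the ring and leave phenoxide 8 for triflation, which is the standard way to ortho-silylaryl triflates from ortho-bromophenols.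

Step 5
Reactants: 10 3-hydroxy-4,5-dimethoxybenzaldehyde
Product: 11 3-(benzyloxy)-4,5-dimethoxybenzaldehyde
Conditions: BnBr, K2CO3, DMF, rt
Reagents that add atoms: benzyl bromide, BrCc1ccccc1
Why: Williamson etherification of the only phenol masks the one group that would otherwise add to the aryne, as an ether that survives organolithium and fluoride and is removed by hydrogenolysis.

Step 6
Reactants: 11 3-(benzyloxy)-4,5-dimethoxybenzaldehyde
Product: 12 1-(benzyloxy)-5-(2,2-dibromovinyl)-2,3-dimethoxybenzene
Conditions: CBr4, PPh3, CH2Cl2, 0 °C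
Reagents that add atoms: carbon tetrabromide, BrC(Br)(Br)Br
Why: The first stage of the Corey–Fuchs sequence is a Wittig-type dibromoolefination that is reliable for electron-rich benzaldehydes.

Step 7
Reactants: 12 1-(benzyloxy)-5-(2,2-dibromovinyl)-2,3-dimethoxybenzene
Product: 14 3-[3-(benzyloxy)-4,5-dimethoxyphenyl]prop-2-ynoic acid, via lithium acetylide 13 (not isolated)
Conditions: n-BuLi (2.1 equiv), THF, −78 °C; CO2 (g), −78 °C to rt; aq. HCl
Reagents that add atoms: carbon dioxide, O=C=O
Why: In the second Corey–Fuchs stage, dehydrobromination and bromine–lithium exchange should give acetylide 13, which is carboxylated by CO2 at a temperature where the benzyl and methyl ethers are inert.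

Step 8
Reactants: 9 2,3,4,5-tetramethoxy-6-(trimethylsilyl)phenyl trifluoromethanesulfonate; 14 3-[3-(benzyloxy)-4,5-dimethoxyphenyl]prop-2-ynoic acid
Product: 17 2-[3-(benzyloxy)-4,5-dimethoxyphenyl]-5,6,7,8-tetramethoxy-4H-chromen-4-one, via tetramethoxybenzyne 15 (not isolated), via hydroxyaryl ynone 16 (not isolated)
Conditions: 9 (1.5 equiv), CsF (4 equiv), THF, 125 °C, sealed tube
Reagents that add atoms: none
Why: Fluoride removes the silyl group of 9 and triflate departs to give aryne 15; the caesium carboxylate of 14 adds to it (O1–C8a), and the ortho aryl anion attacks the adjacent ester carbonyl through a four-membered alkoxide whose opening gives the phenoxide of ynone 16 (C4–C4a). The closest known reaction type is the thermal insertion of arynes into the C–O bond of carboxylic acids, which with 3-arylpropiolic acids runs on to flavones. The pyranone ring then closes by 6-endo-dig oxa-Michael addition of the phenoxide to the aryl-bearing alkyne carbon (O1–C2), and protonation at C3 completes the chromen-4-one. No stereocentre is formed. The aryne addition needs no regiocontrol, because both aryne carbons of 15 are flanked by a methoxy group and are interchanged by the mirror plane of the ring, so either mode gives the same 5,6,7,8-pattern. Acyl migration must outrun protonation of the aryl anion, which the high temperature in aprotic THF should favour, and 6-endo must beat 5-exo closure, which it should because attack at C2 gives a ketone-stabilised allenolate whereas the aurone pathway would pass through an unstabilised vinyl anion.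

Step 9
Reactants: 17 2-[3-(benzyloxy)-4,5-dimethoxyphenyl]-5,6,7,8-tetramethoxy-4H-chromen-4-one
Product: 18 3'-hydroxy-5,6,7,8,4',5'-hexamethoxyflavone
Conditions: H2 (1 atm), 10% Pd/C, EtOAc–MeOH, rt
Reagents that add atoms: none
Why: Palladium-catalysed hydrogenolysis should cleave the benzyl aryl ether at ambient pressure well before the conjugated C2–C3 bond of the flavone is touched, and the six methyl ethers are inert.

**Compound list**

1 | 1,2,3,4-tetramethoxybenzene | COc1ccc(OC)c(OC)c1OC | starting material
2 | (±)-1-[chloro(methoxy)methyl]-2,3,4,5-tetramethoxybenzene (transient, racemic) | COC(Cl)c1cc(OC)c(OC)c(OC)c1OC | intermediate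
3 | 2,3,4,5-tetramethoxybenzaldehyde | COc1cc(C=O)c(OC)c(OC)c1OC | intermediate
4 | 2,3,4,5-tetramethoxyphenyl formate | COc1cc(OC=O)c(OC)c(OC)c1OC | intermediate
5 | 2,3,4,5-tetramethoxyphenol | COc1cc(O)c(OC)c(OC)c1OC | intermediate
6 | 2-bromo-3,4,5,6-tetramethoxyphenol | COc1c(O)c(Br)c(OC)c(OC)c1OC | intermediate
7 | (2-bromo-3,4,5,6-tetramethoxyphenoxy)trimethylsilane | COc1c(O[Si](C)(C)C)c(Br)c(OC)c(OC)c1OC | intermediate
8 | lithium 2,3,4,5-tetramethoxy-6-(trimethylsilyl)phenoxide | COc1c(O[Li])c([Si](C)(C)C)c(OC)c(OC)c1OC | intermediate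
9 | 2,3,4,5-tetramethoxy-6-(trimethylsilyl)phenyl trifluoromethanesulfonate | COc1c(OC)c(OC)c(OS(=O)(=O)C(F)(F)F)c([Si](C)(C)C)c1OC | intermediate
10 | 3-hydroxy-4,5-dimethoxybenzaldehyde | COc1cc(C=O)cc(O)c1OC | starting material
11 | 3-(benzyloxy)-4,5-dimethoxybenzaldehyde | COc1cc(C=O)cc(OCc2ccccc2)c1OC | intermediate
12 | 1-(benzyloxy)-5-(2,2-dibromovinyl)-2,3-dimethoxybenzene | COc1cc(C=C(Br)Br)cc(OCc2ccccc2)c1OC | intermediate
13 | lithium [3-(benzyloxy)-4,5-dimethoxyphenyl]acetylide | [Li]C#Cc1cc(OC)c(OC)c(OCc2ccccc2)c1 | intermediate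
14 | 3-[3-(benzyloxy)-4,5-dimethoxyphenyl]prop-2-ynoic acid | COc1cc(C#CC(=O)O)cc(OCc2ccccc2)c1OC | intermediate
15 | 3,4,5,6-tetramethoxybenzyne | COC1=C(OC)C(OC)=C(OC)C#C1 | intermediate
16 | 3-[3-(benzyloxy)-4,5-dimethoxyphenyl]-1-(2-hydroxy-3,4,5,6-tetramethoxyphenyl)prop-2-yn-1-one | COc1cc(C#CC(=O)c2c(O)c(OC)c(OC)c(OC)c2OC)cc(OCc2ccccc2)c1OC | intermediate
17 | 2-[3-(benzyloxy)-4,5-dimethoxyphenyl]-5,6,7,8-tetramethoxy-4H-chromen-4-one (3'-O-benzyl flavone) | COc1cc(-c2cc(=O)c3c(OC)c(OC)c(OC)c(OC)c3o2)cc(OCc2ccccc2)c1OC | intermediate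
18 | 3'-hydroxy-5,6,7,8,4',5'-hexamethoxyflavone | COc1cc(-c2cc(=O)c3c(OC)c(OC)c(OC)c(OC)c3o2)cc(O)c1OC | target

**Count and risks**

Total step count: 9. Longest linear sequence: 6 (steps 1, 2, 3, 4, 8, 9).

Step 8. The aryl anion may be protonated before the acyl shift, which would end in simple O-arylation of the acid; the alkynoic acid may also lose CO2 at 125 °C, or the ynone may close 5-exo. The fallback is the classical chalcone route to polymethoxyflavones. Phenol 5 would be C-acetylated at its only free position with AcOH and BF3·OEt2 (Friedel–Crafts/Fries acylation) to give 1-(2-hydroxy-3,4,5,6-tetramethoxyphenyl)ethan-1-one F1. Claisen–Schmidt condensation of this with aldehyde 11 (KOH, EtOH) would give (E)-3-[3-(benzyloxy)-4,5-dimethoxyphenyl]-1-(2-hydroxy-3,4,5,6-tetramethoxyphenyl)prop-2-en-1-one F2. Catalytic iodine in DMSO at 120 °C would then cyclise and dehydrogenate the chalcone to flavone 17, where the route is rejoined.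

Step 4. n-Butyllithium may attack silicon of the aryl silyl ether instead of bromine, or the aryllithium may be protonated before the silyl shift in the crowded ring. The fallback avoids halogen–metal exchange. Phenol 5 would be treated with isopropyl isocyanate and Et3N to give 2,3,4,5-tetramethoxyphenyl N-isopropylcarbamate F3. In situ N-silylation (TMSOTf, TMEDA), carbamate-directed ortho-lithiation (n-BuLi, TMEDA, −78 °C) and a TMSCl quench would give 2,3,4,5-tetramethoxy-6-(trimethylsilyl)phenyl N-isopropylcarbamate F4. DBU and Et2NH in MeCN would cleave the carbamate to 2,3,4,5-tetramethoxy-6-(trimethylsilyl)phenol F5, which PhNTf2 in the same flask would triflate to 9.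

Step 3. The para-methoxyphenol may be oxidised to a quinone instead of undergoing ring substitution. The fallback brominates before the phenol exists. Aldehyde 3 would be brominated at its last free position (Br2, NaOAc, AcOH) to give 2-bromo-3,4,5,6-tetramethoxybenzaldehyde F6. Baeyer–Villiger oxidation with mCPBA would give 2-bromo-3,4,5,6-tetramethoxyphenyl formate F7, and methanolysis (K2CO3, MeOH) would return bromophenol 6.

Further compounds
F1 | step 8 | 1-(2-hydroxy-3,4,5,6-tetramethoxyphenyl)ethan-1-one | CC(=O)c1c(O)c(OC)c(OC)c(OC)c1OC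
F2 | step 8 | (E)-3-[3-(benzyloxy)-4,5-dimethoxyphenyl]-1-(2-hydroxy-3,4,5,6-tetramethoxyphenyl)prop-2-en-1-one | COc1cc(/C=C/C(=O)c2c(O)c(OC)c(OC)c(OC)c2OC)cc(OCc2ccccc2)c1OC
F3 | step 4 | 2,3,4,5-tetramethoxyphenyl N-isopropylcarbamate | CC(C)NC(=O)Oc1cc(OC)c(OC)c(OC)c1OC
F4 | step 4 | 2,3,4,5-tetramethoxy-6-(trimethylsilyl)phenyl N-isopropylcarbamate | CC(C)NC(=O)Oc1c(OC)c(OC)c(OC)c(OC)c1[Si](C)(C)C
F5 | step 4 | 2,3,4,5-tetramethoxy-6-(trimethylsilyl)phenol | COc1c(O)c([Si](C)(C)C)c(OC)c(OC)c1OC
F6 | step 3 | 2-bromo-3,4,5,6-tetramethoxybenzaldehyde | COc1c(Br)c(C=O)c(OC)c(OC)c1OC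
F7 | step 3 | 2-bromo-3,4,5,6-tetramethoxyphenyl formate | COc1c(Br)c(OC=O)c(OC)c(OC)c1OC
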